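**Retrosynthetic overview**

1. The target is a trans-(3R,4R)-dibenzylbutyrolactone (lactone atoms O1, C2(=O), C3 with the ring A benzyl, C4 with the ring B benzyl, C5H2) whose ring B carries at its C5 an (S)-α-aryl-β-hydroxy ketone to ring C. The ketone is unveiled last by benzylic oxidation of a syn-aldol-derived 1,3-diol that is carried as a temporary 1,3-dioxane, followed by debenzylation.
2. Key disconnection: the O1–C2(=O) unit of the lactone is removed as CO2 (supplied by formate). This leaves an acyclic (R)-homoallylic chloride, ring A–CH=CH–CH(CH2–ring B)–CH2Cl. The CO2 radical anion adds to the alkene carbon that becomes C3, and the carboxylate then closes onto C5.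
3. Enabling feature: lactone C3 is homobenzylic to ring A, so as a styrene carbon it is the only site the CO2 radical anion attacks (the radical lands on the ring A benzylic carbon). O1 sits on the primary carbon C5, 1,3 to C3, so the new carboxylate closes 5-exo-tet.
4. C4 comes from an Evans alkylation of a styrylacetyl imide with the ring B benzylic bromide. The side-chain stereocentre comes from an Evans syn-aldol of a ring B arylacetyl imide with O-benzylvanillin. C3 is set by base equilibration to trans.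
5. Ring order: rings A, B and C are bought as vanillin-type arenes; the temporary dioxane is closed in step 9; the lactone (step 16) is the only ring of the target that is built.

Key step: step 16

Remark on the chemistry: the alkene of 18–23 is drawn E, but a Z contaminant is tolerated because both isomers give the same lactone in step 16. Abbreviations in names: Bn = benzyl; ArB = 4-(benzyloxy)-3-[(4R,5S)-4-(4-benzyloxy-3-methoxyphenyl)-2,2-dimethyl-1,3-dioxan-5-yl]-5-methoxyphenyl.

**Route**

Step 1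
Reactants: 1 methyl vanillate; 2 allyl bromide
Product: 3 methyl 4-(allyloxy)-3-methoxybenzoate
Conditions: K2CO3, acetone, reflux
Reagents that add atoms: none
Why: Williamson ether synthesis; the phenoxide displaces bromide from allyl bromide in an SN2 reaction.

Step 2
Reactants: 3 methyl 4-(allyloxy)-3-methoxybenzoate
Product: 4 methyl 3-allyl-4-hydroxy-5-methoxybenzoate
Conditions: N,N-diethylaniline, 200 °C
Reagents that add atoms: none
Why: Aromatic Claisen rearrangement; the [3,3] shift can only deliver the allyl group to the single free ortho position (ring B C5), and tautomerisation restores the phenol.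

Step 3
Reactants: 4 methyl 3-allyl-4-hydroxy-5-methoxybenzoate
Product: 5 methyl 3-allyl-4-(benzyloxy)-5-methoxybenzoate
Conditions: BnBr, K2CO3, DMF, 60 °C
Reagents that add atoms: benzyl bromide, BrCc1ccccc1
Why: Williamson benzylation protects the hindered phenol as an ether that survives bases, hydrides and radicals.

Step 4
Reactants: 5 methyl 3-allyl-4-(benzyloxy)-5-methoxybenzoate
Product: 7 methyl 4-(benzyloxy)-3-methoxy-5-(2-oxoethyl)benzoate, via vicinal diol 6 (not isolated)
Conditions: OsO4 (2 mol%), NaIO4 (4 equiv), 2,6-lutidine, 1,4-dioxane/H2O, rt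
Reagents that add atoms: sodium periodate, [Na+].[O-]I(=O)(=O)=O
Why: Lemieux–Johnson oxidation; dihydroxylation of the terminal alkene and periodate cleavage of the diol give the arylacetaldehyde, with lutidine suppressing over-oxidation.

Step 5
Reactants: 7 methyl 4-(benzyloxy)-3-methoxy-5-(2-oxoethyl)benzoate
Product: 8 2-[2-(benzyloxy)-3-methoxy-5-(methoxycarbonyl)phenyl]acetic acid
Conditions: NaClO2, NaH2PO4, 2-methyl-2-butene, tBuOH/H2O, rt
Reagents that add atoms: sodium chlorite, [Na+].[O-]Cl=O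
Why: Pinnick oxidation converts the enolisable aldehyde into the acid under buffered conditions, with the alkene scavenger keeping hypochlorite off the arene.

Step 6
Reactants: 8 2-[2-(benzyloxy)-3-methoxy-5-(methoxycarbonyl)phenyl]acetic acid; 9 (R)-4-benzyl-2-oxazolidinone
Product: 11 methyl 4-(benzyloxy)-3-{2-[(4R)-4-benzyl-2-oxooxazolidin-3-yl]-2-oxoethyl}-5-methoxybenzoate, via pivalic mixed anhydride 10 (not isolated)
Conditions: PivCl, Et3N, THF, −20 °C; then 9, LiCl, rt
Reagents that add atoms: none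
Why: N-Acylation of the oxazolidinone through the mixed anhydride (LiCl/Et3N protocol) avoids strong base, so the methyl ester and the acidic arylacetyl CH2 are untouched.

Step 7
Reactants: 11 arylacetyl imide; 12 4-(benzyloxy)-3-methoxybenzaldehyde
Product: 13 methyl 4-(benzyloxy)-3-{(2R,3R)-1-[(4R)-4-benzyl-2-oxooxazolidin-3-yl]-3-[4-(benzyloxy)-3-methoxyphenyl]-3-hydroxy-1-oxopropan-2-yl}-5-methoxybenzoate
Conditions: Bu2BOTf, iPr2NEt, CH2Cl2, −78 to 0 °C; then 12, −78 to 0 °C; pH 7 buffer, MeOH, H2O2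
Reagents that add atoms: none
Why: Evans syn-aldol reaction; the Z-boron enolate reacts through a Zimmerman–Traxler chair on the face dictated by the (R)-auxiliary, which sets the aryl-bearing carbon as 2R (the future S centre next to the ketone) and the carbinol as 3R (later oxidised away).

Step 8
Reactants: 13 syn-aldol adduct
Product: 14 (1R,2S)-1-[4-(benzyloxy)-3-methoxyphenyl]-2-[2-(benzyloxy)-5-(hydroxymethyl)-3-methoxyphenyl]propane-1,3-diol
Conditions: LiBH4 (excess), THF/MeOH, 0 to 50 °C; aq. NH4Cl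
Reagents that add atoms: none
Why: Reductive cleavage of the imide by LiBH4 releases the primary alcohol without touching the α-stereocentre, and the same hydride reduces the methyl benzoate to the benzylic alcohol on warming.

Step 9
Reactants: 14 triol
Product: 15 {4-(benzyloxy)-3-[(4R,5S)-4-[4-(benzyloxy)-3-methoxyphenyl]-2,2-dimethyl-1,3-dioxan-5-yl]-5-methoxyphenyl}methanol (ArB–CH2OH)
Conditions: 2,2-dimethoxypropane, pyridinium p-toluenesulfonate (cat.), CH2Cl2, rt; Et3N quench
Reagents that add atoms: 2,2-dimethoxypropane, COC(C)(C)OC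
Why: Acid-catalysed transketalisation closes the 1,3-diol to the six-membered isopropylidene acetal under thermodynamic control, leaving the isolated benzylic alcohol free.

Step 10
Reactants: 15 ArB–CH2OH
Product: 16 (4R,5S)-4-[4-(benzyloxy)-3-methoxyphenyl]-5-[2-(benzyloxy)-5-(bromomethyl)-3-methoxyphenyl]-2,2-dimethyl-1,3-dioxane (ArB–CH2Br)
Conditions: PPh3, CBr4, CH2Cl2, 0 °C
Reagents that add atoms: carbon tetrabromide, BrC(Br)(Br)Br
Why: Appel bromination converts the benzylic alcohol into the bromide under neutral conditions that spare the acetonide.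

Step 11
Reactants: 12 4-(benzyloxy)-3-methoxybenzaldehyde; 17 (2-carboxyethyl)triphenylphosphonium bromide
Product: 18 (E)-4-[4-(benzyloxy)-3-methoxyphenyl]but-3-enoic acid
Conditions: NaN(SiMe3)2 (2.2 equiv), THF, 0 °C; then 12, −78 °C to rt; aq. HCl
Reagents that add atoms: none
Why: Wittig olefination with the carboxylate-bearing ylide gives the styrylacetic acid, and the alkene stays out of conjugation with the carboxylate because it is conjugated to ring A.

Step 12
Reactants: 18 styrylacetic acid; 9 (R)-4-benzyl-2-oxazolidinone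
Product: 20 (R)-4-benzyl-3-{(E)-4-[4-(benzyloxy)-3-methoxyphenyl]but-3-enoyl}oxazolidin-2-one, via pivalic mixed anhydride 19 (not isolated)
Conditions: PivCl, Et3N, THF, −20 °C; then 9, LiCl, rt
Reagents that add atoms: none
Why: Mixed-anhydride N-acylation of the oxazolidinone, as in step 6, proceeds without a strong base that could move the double bond.

Step 13
Reactants: 20 styrylacetyl imide; 16 ArB–CH2Br
Product: 21 (R)-4-benzyl-3-{(2R,3E)-2-(ArB-methyl)-4-[4-(benzyloxy)-3-methoxyphenyl]but-3-enoyl}oxazolidin-2-one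
Conditions: NaN(SiMe3)2, THF, −78 °C; then 16, −78 to −40 °C; AcOH quench
Reagents that add atoms: none
Why: Evans asymmetric alkylation; the chelated Z-sodium dienolate is alkylated at its α-carbon by the reactive benzylic bromide on the face opposite the auxiliary benzyl group, which sets the future lactone C4 as R.

Step 14
Reactants: 21 alkylated imide
Product: 22 (2R,3E)-2-(ArB-methyl)-4-[4-(benzyloxy)-3-methoxyphenyl]but-3-en-1-ol
Conditions: LiBH4, THF/MeOH, 0 °C; aq. NH4Cl
Reagents that add atoms: none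
Why: Reductive removal of the auxiliary by LiBH4 gives the primary alcohol without epimerising the adjacent stereocentre.

Step 15
Reactants: 22 homoallylic alcohol
Product: 23 (4R,5S)-4-[4-(benzyloxy)-3-methoxyphenyl]-5-{2-(benzyloxy)-5-[(2R,3E)-4-[4-(benzyloxy)-3-methoxyphenyl]-2-(chloromethyl)but-3-en-1-yl]-3-methoxyphenyl}-2,2-dimethyl-1,3-dioxane
Conditions: PPh3, CCl4, CH2Cl2, 40 °C
Reagents that add atoms: carbon tetrachloride, ClC(Cl)(Cl)Cl
Why: Appel chlorination installs a primary chloride that resists reduction by the CO2 radical anion and intermolecular displacement by formate, yet is displaced intramolecularly by a carboxylate.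

Step 16
Reactants: 23 homoallylic chloride
Product: 25 (4R)-3-[4-(benzyloxy)-3-methoxybenzyl]-4-(ArB-methyl)dihydrofuran-2(3H)-one (both C3 epimers), via potassium chlorocarboxylate 24 (not isolated)
Conditions: HCO2K (5 equiv), 1-adamantanethiol (20 mol%), 2,4,5,6-tetrakis(carbazol-9-yl)isophthalonitrile (4CzIPN, 2 mol%), DMSO, 450 nm LEDs, 25 °C; then dark, 60 °C
Reagents that add atoms: potassium formate, [K+].[O-]C=O
Why: Photoexcited 4CzIPN starts a thiol-mediated radical chain in which the thiyl radical abstracts hydrogen from formate, the CO2 radical anion adds to the styrene carbon remote from ring A (Giese-type addition) and the resulting ring A benzylic radical is quenched by the thiol, so the C2–C3 bond forms as in the known photochemical formate hydrocarboxylation of styrenes; on warming, carboxylate 24 displaces the primary chloride as in the known lactonisation of γ-halo carboxylates, forming the O1–C5 bond. The only ring closed is the lactone, by a 5-exo-tet substitution. The new stereocentre C3 is created in the radical addition under weak 1,2-induction from C4 and is therefore expected as an epimer mixture, which step 17 converges to trans; C4 is not touched. The step needs regioselective CO2 attack at C3, secured by the ring A aryl group that stabilises the adduct radical, and intramolecular O-alkylation, secured by the 1,3 relation of the carboxylate carbon and the CH2Cl group. The allylic C4–H must not be abstracted, which the bulky tertiary thiol and the large excess of formate are chosen to suppress. Benzyl ethers, the acetonide and the unactivated alkyl chloride should be inert to the CO2 radical anion.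

Step 17
Reactants: 25 lactone epimer mixture
Product: 26 (3R,4R)-3-[4-(benzyloxy)-3-methoxybenzyl]-4-(ArB-methyl)dihydrofuran-2(3H)-one
Conditions: KOtBu (0.2 equiv), THF/tBuOH, 0 °C to rt; AcOH quench
Reagents that add atoms: none
Why: Base-mediated epimerisation through the lactone enolate equilibrates C3 to the thermodynamically preferred trans arrangement relative to the fixed C4 centre.

Step 18
Reactants: 26 trans-lactone acetonide
Product: 27 (3R,4R)-3-[4-(benzyloxy)-3-methoxybenzyl]-4-{4-(benzyloxy)-3-[(1R,2S)-1-(4-benzyloxy-3-methoxyphenyl)-1,3-dihydroxypropan-2-yl]-5-methoxybenzyl}dihydrofuran-2(3H)-one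
Conditions: 1 M aq. HCl, THF, rt
Reagents that add atoms: none
Why: Mild aqueous acid hydrolysis of the isopropylidene acetal frees the 1,3-diol while the lactone, benzyl ethers and the non-enolisable stereocentres stay intact.

Step 19
Reactants: 27 diol
Product: 28 (3R,4R)-3-[4-(benzyloxy)-3-methoxybenzyl]-4-{4-(benzyloxy)-3-[(2S)-1-(4-benzyloxy-3-methoxyphenyl)-3-hydroxy-1-oxopropan-2-yl]-5-methoxybenzyl}dihydrofuran-2(3H)-one
Conditions: activated MnO2 (excess), CH2Cl2, rt
Reagents that add atoms: none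
Why: MnO2 oxidises the electron-rich secondary benzylic alcohol chemoselectively to the aryl ketone and leaves the unactivated primary alcohol, under neutral heterogeneous conditions meant to preserve the α-stereocentre.

Step 20
Reactants: 28 tribenzyl ether ketone
Product: 29 (3R,4R)-4-{4-hydroxy-3-[(2S)-3-hydroxy-1-(4-hydroxy-3-methoxyphenyl)-1-oxopropan-2-yl]-5-methoxybenzyl}-3-(4-hydroxy-3-methoxybenzyl)dihydrofuran-2(3H)-one (target)
Conditions: H2 (1 atm), Pd/C (10 wt%), EtOAc, rt
Reagents that add atoms: none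
Why: Catalytic hydrogenolysis removes the three benzyl ethers under neutral conditions, and the electron-rich aryl ketone is expected to be reduced more slowly than the O-benzyl groups are cleaved.

**Compound list**

1 | methyl vanillate (methyl 4-hydroxy-3-methoxybenzoate) | COC(=O)c1ccc(O)c(OC)c1 | starting material
2 | allyl bromide | C=CCBr | starting material
3 | methyl 4-(allyloxy)-3-methoxybenzoate | COC(=O)c1ccc(OCC=C)c(OC)c1 | intermediate
4 | methyl 3-allyl-4-hydroxy-5-methoxybenzoate | COC(=O)c1cc(CC=C)c(O)c(OC)c1 | intermediate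
5 | methyl 3-allyl-4-(benzyloxy)-5-methoxybenzoate | COC(=O)c1cc(CC=C)c(OCc2ccccc2)c(OC)c1 | intermediate
6 | methyl 4-(benzyloxy)-3-(2,3-dihydroxypropyl)-5-methoxybenzoate | COC(=O)c1cc(CC(O)CO)c(OCc2ccccc2)c(OC)c1 | intermediate (not isolated)
7 | methyl 4-(benzyloxy)-3-methoxy-5-(2-oxoethyl)benzoate | COC(=O)c1cc(CC=O)c(OCc2ccccc2)c(OC)c1 | intermediate
8 | 2-[2-(benzyloxy)-3-methoxy-5-(methoxycarbonyl)phenyl]acetic acid | COC(=O)c1cc(CC(=O)O)c(OCc2ccccc2)c(OC)c1 | intermediate
9 | (R)-4-benzyl-2-oxazolidinone | O=C1N[C@H](Cc2ccccc2)CO1 | starting material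
10 | mixed anhydride of 8 with pivalic acid | COC(=O)c1cc(CC(=O)OC(=O)C(C)(C)C)c(OCc2ccccc2)c(OC)c1 | intermediate (not isolated)
11 | methyl 4-(benzyloxy)-3-{2-[(4R)-4-benzyl-2-oxooxazolidin-3-yl]-2-oxoethyl}-5-methoxybenzoate | COC(=O)c1cc(CC(=O)N2[C@H](Cc3ccccc3)COC2=O)c(OCc4ccccc4)c(OC)c1 | intermediate
12 | 4-(benzyloxy)-3-methoxybenzaldehyde (O-benzylvanillin) | COc1cc(C=O)ccc1OCc1ccccc1 | starting material
13 | methyl 4-(benzyloxy)-3-{(2R,3R)-1-[(4R)-4-benzyl-2-oxooxazolidin-3-yl]-3-[4-(benzyloxy)-3-methoxyphenyl]-3-hydroxy-1-oxopropan-2-yl}-5-methoxybenzoate | COC(=O)c1cc([C@@H](C(=O)N2[C@H](Cc3ccccc3)COC2=O)[C@@H](O)c5ccc(OCc6ccccc6)c(OC)c5)c(OCc4ccccc4)c(OC)c1 | intermediate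
14 | (1R,2S)-1-[4-(benzyloxy)-3-methoxyphenyl]-2-[2-(benzyloxy)-5-(hydroxymethyl)-3-methoxyphenyl]propane-1,3-diol | OCc1cc([C@@H](CO)[C@@H](O)c5ccc(OCc6ccccc6)c(OC)c5)c(OCc4ccccc4)c(OC)c1 | intermediate
15 | {4-(benzyloxy)-3-[(4R,5S)-4-[4-(benzyloxy)-3-methoxyphenyl]-2,2-dimethyl-1,3-dioxan-5-yl]-5-methoxyphenyl}methanol | OCc1cc([C@H]2COC(C)(C)O[C@H]2c5ccc(OCc6ccccc6)c(OC)c5)c(OCc4ccccc4)c(OC)c1 | intermediate
16 | (4R,5S)-4-[4-(benzyloxy)-3-methoxyphenyl]-5-[2-(benzyloxy)-5-(bromomethyl)-3-methoxyphenyl]-2,2-dimethyl-1,3-dioxane | BrCc1cc([C@H]2COC(C)(C)O[C@H]2c5ccc(OCc6ccccc6)c(OC)c5)c(OCc4ccccc4)c(OC)c1 | intermediate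
17 | (2-carboxyethyl)triphenylphosphonium bromide | OC(=O)CC[P+](c1ccccc1)(c1ccccc1)c1ccccc1.[Br-] | starting material
18 | (E)-4-[4-(benzyloxy)-3-methoxyphenyl]but-3-enoic acid | COc1cc(/C=C/CC(=O)O)ccc1OCc1ccccc1 | intermediate
19 | mixed anhydride of 18 with pivalic acid | COc1cc(/C=C/CC(=O)OC(=O)C(C)(C)C)ccc1OCc1ccccc1 | intermediate (not isolated)
20 | (R)-4-benzyl-3-{(E)-4-[4-(benzyloxy)-3-methoxyphenyl]but-3-enoyl}oxazolidin-2-one | COc1cc(/C=C/CC(=O)N2[C@H](Cc3ccccc3)COC2=O)ccc1OCc1ccccc1 | intermediate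
21 | (R)-4-benzyl-3-{(2R,3E)-2-(ArB-methyl)-4-[4-(benzyloxy)-3-methoxyphenyl]but-3-enoyl}oxazolidin-2-one | COc1cc(/C=C/[C@@H](Cc2cc([C@H]3COC(C)(C)O[C@H]3c4ccc(OCc5ccccc5)c(OC)c4)c(OCc6ccccc6)c(OC)c2)C(=O)N7[C@H](Cc8ccccc8)COC7=O)ccc1OCc1ccccc1 | intermediate
22 | (2R,3E)-2-(ArB-methyl)-4-[4-(benzyloxy)-3-methoxyphenyl]but-3-en-1-ol | COc1cc(/C=C/[C@@H](Cc2cc([C@H]3COC(C)(C)O[C@H]3c4ccc(OCc5ccccc5)c(OC)c4)c(OCc6ccccc6)c(OC)c2)CO)ccc1OCc1ccccc1 | intermediate
23 | (4R,5S)-4-[4-(benzyloxy)-3-methoxyphenyl]-5-{2-(benzyloxy)-5-[(2R,3E)-4-[4-(benzyloxy)-3-methoxyphenyl]-2-(chloromethyl)but-3-en-1-yl]-3-methoxyphenyl}-2,2-dimethyl-1,3-dioxane | COc1cc(/C=C/[C@@H](Cc2cc([C@H]3COC(C)(C)O[C@H]3c4ccc(OCc5ccccc5)c(OC)c4)c(OCc6ccccc6)c(OC)c2)CCl)ccc1OCc1ccccc1 | intermediate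
24 | potassium (3R)-2-[4-(benzyloxy)-3-methoxybenzyl]-4-chloro-3-(ArB-methyl)butanoate (both C2 epimers) | COc1cc(CC(C(=O)[O-])[C@@H](Cc2cc([C@H]3COC(C)(C)O[C@H]3c4ccc(OCc5ccccc5)c(OC)c4)c(OCc6ccccc6)c(OC)c2)CCl)ccc1OCc1ccccc1.[K+] | intermediate (not isolated)
25 | (4R)-3-[4-(benzyloxy)-3-methoxybenzyl]-4-(ArB-methyl)dihydrofuran-2(3H)-one (both C3 epimers) | COc1cc(CC2C(=O)OC[C@@H]2Cc2cc([C@H]3COC(C)(C)O[C@H]3c4ccc(OCc5ccccc5)c(OC)c4)c(OCc6ccccc6)c(OC)c2)ccc1OCc1ccccc1 | intermediate
26 | (3R,4R)-3-[4-(benzyloxy)-3-methoxybenzyl]-4-(ArB-methyl)dihydrofuran-2(3H)-one | COc1cc(C[C@H]2C(=O)OC[C@@H]2Cc2cc([C@H]3COC(C)(C)O[C@H]3c4ccc(OCc5ccccc5)c(OC)c4)c(OCc6ccccc6)c(OC)c2)ccc1OCc1ccccc1 | intermediate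
27 | (3R,4R)-3-[4-(benzyloxy)-3-methoxybenzyl]-4-{4-(benzyloxy)-3-[(1R,2S)-1-(4-benzyloxy-3-methoxyphenyl)-1,3-dihydroxypropan-2-yl]-5-methoxybenzyl}dihydrofuran-2(3H)-one | COc1cc(C[C@H]2C(=O)OC[C@@H]2Cc2cc([C@@H](CO)[C@@H](O)c4ccc(OCc5ccccc5)c(OC)c4)c(OCc6ccccc6)c(OC)c2)ccc1OCc1ccccc1 | intermediate
28 | (3R,4R)-3-[4-(benzyloxy)-3-methoxybenzyl]-4-{4-(benzyloxy)-3-[(2S)-1-(4-benzyloxy-3-methoxyphenyl)-3-hydroxy-1-oxopropan-2-yl]-5-methoxybenzyl}dihydrofuran-2(3H)-one | COc1cc(C[C@H]2C(=O)OC[C@@H]2Cc2cc([C@@H](CO)C(=O)c4ccc(OCc5ccccc5)c(OC)c4)c(OCc6ccccc6)c(OC)c2)ccc1OCc1ccccc1 | intermediate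
29 | (3R,4R)-4-{4-hydroxy-3-[(2S)-3-hydroxy-1-(4-hydroxy-3-methoxyphenyl)-1-oxopropan-2-yl]-5-methoxybenzyl}-3-(4-hydroxy-3-methoxybenzyl)dihydrofuran-2(3H)-one | COc1cc(C[C@H]2C(=O)OC[C@@H]2Cc2cc(OC)c(O)c([C@@H](CO)C(=O)c3ccc(O)c(OC)c3)c2)ccc1O | target

**Step count and risks**

Total step count: 20. Longest linear sequence: 18 steps (steps 1–10, then 13–20, from methyl vanillate).

Steps most likely to fail:

Step 16. The thiyl radical may abstract the allylic hydrogen at the future lactone C4 and erode its configuration. The excited photocatalyst may also oxidise the electron-rich styrene, and radical addition to this internal, electron-rich alkene may be slow. The fallback builds the lactone by the classical enolate route without radicals, setting out from bromide 16. The sodium enolate of tert-butyl 4-[(4R)-4-benzyl-2-oxooxazolidin-3-yl]-4-oxobutanoate (NaN(SiMe3)2, THF, −78 °C) is alkylated with 16 to give the succinate imide F1. LiBH4 removes the auxiliary to give the hydroxy tert-butyl ester F2, which closes with catalytic KOtBu in THF to the monosubstituted (4R)-lactone F3. The lithium enolate of F3 (LiN(SiMe3)2, THF, −78 °C) is alkylated with 4-(benzyloxy)-3-methoxybenzyl bromide anti to the C4 substituent, which rejoins the route at 26.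

Step 19. The β-hydroxy ketone may undergo retro-aldol loss of formaldehyde or epimerisation next to the new ketone on the MnO2 surface, or the hindered carbinol may oxidise sluggishly. The fallback sets out from diol 27. The primary alcohol is silylated selectively (TBSCl, imidazole, DMF, 0 °C) to the mono-silyl ether F4. Buffered Dess–Martin oxidation (NaHCO3, CH2Cl2) gives the silyl ketone F5, and HF·pyridine in THF removes the silyl group, rejoining the route at 28.

Step 20. The aryl ketone may be over-reduced, the benzylic C–O bond hydrogenolysed, or the centre next to the ketone epimerised on the palladium surface during the triple debenzylation. The fallback reverses the order and sets out from diol 27. Hydrogenolysis before any ketone exists (H2, Pd/C, EtOAc/EtOH) gives the triphenol diol F6. The carbinol C–H para to the free phenol of ring C, the most hydridic benzylic position, is then oxidised with DDQ (1.05 equiv, 1,4-dioxane, 0 °C to rt), which arrives directly at 29.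

**Further compounds**

F1 | step 16 | tert-butyl (3R)-4-[(4R)-4-benzyl-2-oxooxazolidin-3-yl]-3-(ArB-methyl)-4-oxobutanoate | CC(C)(C)OC(=O)C[C@@H](Cc1cc([C@H]2COC(C)(C)O[C@H]2c3ccc(OCc4ccccc4)c(OC)c3)c(OCc5ccccc5)c(OC)c1)C(=O)N6[C@H](Cc7ccccc7)COC6=O
F2 | step 16 | tert-butyl (3R)-3-(ArB-methyl)-4-hydroxybutanoate | CC(C)(C)OC(=O)C[C@@H](Cc1cc([C@H]2COC(C)(C)O[C@H]2c3ccc(OCc4ccccc4)c(OC)c3)c(OCc5ccccc5)c(OC)c1)CO
F3 | step 16 | (4R)-4-(ArB-methyl)dihydrofuran-2(3H)-one | O=C1OC[C@H](Cc2cc([C@H]3COC(C)(C)O[C@H]3c4ccc(OCc5ccccc5)c(OC)c4)c(OCc6ccccc6)c(OC)c2)C1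
F4 | step 19 | primary tert-butyldimethylsilyl ether of diol 27 | COc1cc(C[C@H]2C(=O)OC[C@@H]2Cc2cc([C@@H](CO[Si](C)(C)C(C)(C)C)[C@@H](O)c4ccc(OCc5ccccc5)c(OC)c4)c(OCc6ccccc6)c(OC)c2)ccc1OCc1ccccc1
F5 | step 19 | primary tert-butyldimethylsilyl ether of ketone 28 | COc1cc(C[C@H]2C(=O)OC[C@@H]2Cc2cc([C@@H](CO[Si](C)(C)C(C)(C)C)C(=O)c4ccc(OCc5ccccc5)c(OC)c4)c(OCc6ccccc6)c(OC)c2)ccc1OCc1ccccc1
F6 | step 20 | (3R,4R)-4-{4-hydroxy-3-[(1R,2S)-1,3-dihydroxy-1-(4-hydroxy-3-methoxyphenyl)propan-2-yl]-5-methoxybenzyl}-3-(4-hydroxy-3-methoxybenzyl)dihydrofuran-2(3H)-one | COc1cc(C[C@H]2C(=O)OC[C@@H]2Cc2cc([C@@H](CO)[C@@H](O)c4ccc(O)c(OC)c4)c(O)c(OC)c2)ccc1O
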